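Ring A of the anisyl-bearing flavanone is closed last, and the whole plan hinges on that. Its six carbons C4a, C5, C6, C7, C8 and C8a carry oxygen at C5, C7 and C8a and share the C4a–C8a edge with the pyranone. That edge, as the enol-ether double bond of a 2,3-cis-dihydropyran-4-one, is used as the alkene half of a vinylketene. The precursor is this dihydropyranone with a diazoacetyl group on C8a, with all four stereocentres and the benzyl-protected second flavanone already in place. Irradiation with (triisopropylsiloxy)acetylene then forms C5–C6, C7–C8 and C4a–C5 in one neutral operation, giving ring A with 5-OH free and O7 silylated.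

Key step: step 12

Labels: C2–C8a denote the anisyl flavanone (unit 1; pyranone C5 and C6 become C4a and C8a) and C2''–C8a'' the second flavanone (unit 2). Flv = (2R,3S)-5,7-bis(benzyloxy)-2-[4-(benzyloxy)phenyl]-4-oxo-3,4-dihydro-2H-chromen-3-yl. The target is 2S,3S,2''R,3''S (unit 1 cis, unit 2 trans).
Assumption: (triisopropylsiloxy)acetylene 21 is bought as a speciality reagent.

Step 1
Reactants: 1 2,4,6-trihydroxyacetophenone
Product: 2 1-[2,4-bis(benzyloxy)-6-hydroxyphenyl]ethan-1-one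
Conditions: BnBr (2.1 equiv), K2CO3, DMF, rt
Reagents that add atoms: benzyl bromide, BrCc1ccccc1
Why: Williamson ether synthesis: the carbonate base alkylates the para and one ortho phenol, whereas the remaining ortho hydroxyl, hydrogen-bonded to the acetyl carbonyl, is too weakly nucleophilic to react and stays free for the chromone closure.

Step 2
Reactants: 2 1-[2,4-bis(benzyloxy)-6-hydroxyphenyl]ethan-1-one
Product: 4 5,7-bis(benzyloxy)-4H-chromen-4-one, via enaminone 3 (not isolated)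
Conditions: Me2NCH(OMe)2, toluene, 100 °C; then conc. HCl, CH2Cl2, 40 °C
Reagents that add atoms: N,N-dimethylformamide dimethyl acetal, COC(OC)N(C)C
Why: Enaminone condensation at the acetyl methyl group followed by acid-promoted intramolecular oxa-Michael addition of the free phenol and elimination of dimethylamine, the standard chromone annulation of 2-hydroxyacetophenones.

Step 3
Reactants: 4 5,7-bis(benzyloxy)-4H-chromen-4-one; 5 4-(benzyloxy)phenylboronic acid
Product: 6 (2R)-5,7-bis(benzyloxy)-2-[4-(benzyloxy)phenyl]-2,3-dihydro-4H-chromen-4-one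
Conditions: Pd(OCOCF3)2 (5 mol%), (S)-4-tert-butyl-2-(pyridin-2-yl)-4,5-dihydrooxazole [(S)-t-BuPyOx, 6 mol%], NH4PF6, H2O, ClCH2CH2Cl, 60 °C
Reagents that add atoms: none
Why: Asymmetric conjugate addition of an arylboronic acid to a chromone: the aryl group is transferred from the Pd(OCOCF3)2/(S)-t-BuPyOx catalyst to one enantioface of C2'' (catalyst control, 2''R expected by analogy with the parent chromone) and water protonates C3''.

Step 4
Reactants: 6 (2R)-5,7-bis(benzyloxy)-2-[4-(benzyloxy)phenyl]-2,3-dihydro-4H-chromen-4-one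
Product: 8 (2R,3S)-3-allyl-5,7-bis(benzyloxy)-2-[4-(benzyloxy)phenyl]-2,3-dihydro-4H-chromen-4-one (2,3-trans), via lithium enolate 7 (not isolated)
Conditions: LiN(SiMe3)2, THF, −78 °C; allyl iodide, −78 °C; aq NH4Cl at −78 °C
Reagents that add atoms: allyl iodide, C=CCI
Why: Kinetic enolate alkylation: the lithium enolate 7, kept at −78 °C to suppress retro-oxa-Michael ring opening, is allylated anti to the C2'' aryl group, which sets C3'' as 3''S (2,3-trans, also the thermodynamically favoured arrangement).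

Step 5
Reactants: 8 (2R,3S)-3-allyl-5,7-bis(benzyloxy)-2-[4-(benzyloxy)phenyl]-2,3-dihydro-4H-chromen-4-one
Product: 9 2-Flv-acetaldehyde, that is 2-[(2R,3S)-5,7-bis(benzyloxy)-2-[4-(benzyloxy)phenyl]-4-oxo-3,4-dihydro-2H-chromen-3-yl]acetaldehyde
Conditions: O3, CH2Cl2/MeOH, −78 °C; then Me2S, −78 °C to rt
Reagents that add atoms: ozone, [O-][O+]=O
Why: Ozonolysis with reductive work-up cleaves the only alkene to the aldehyde, the acyl-deactivated arene and the benzyl ethers being much slower to react at −78 °C with a metered ozone dose.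

Step 6
Reactants: 9 2-Flv-acetaldehyde; 10 3,3-diethoxyprop-1-yne (propargylaldehyde diethyl acetal)
Product: 11 1-Flv-5,5-diethoxypent-3-yn-2-ol (both carbinol epimers)
Conditions: 10, n-BuLi, THF, −78 °C; then 9, −78 °C; aq NH4Cl
Reagents that add atoms: none
Why: Nucleophilic 1,2-addition of a lithium acetylide, which at −78 °C attacks the aldehyde much faster than the hindered, donor-deactivated aryl ketone; the new carbinol centre is left uncontrolled because it is oxidised in step 7.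

Step 7
Reactants: 11 1-Flv-5,5-diethoxypent-3-yn-2-ol
Product: 12 1-Flv-5,5-diethoxypent-3-yn-2-one
Conditions: Dess–Martin periodinane, CH2Cl2, 0 °C to rt
Reagents that add atoms: none
Why: Dess–Martin oxidation converts the propargylic alcohol into the ynone under essentially neutral conditions that spare the acetal, the benzyl ethers and the enolisable C3'' centre.

Step 8
Reactants: 12 1-Flv-5,5-diethoxypent-3-yn-2-one; 13 4-methoxybenzaldehyde
Product: 15 (1S,2S)-2-Flv-6,6-diethoxy-1-hydroxy-1-(4-methoxyphenyl)hex-4-yn-3-one, via boron enolate 14 (not isolated)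
Conditions: (−)-Ipc2BOTf, iPr2NEt, CH2Cl2, −78 °C; then 13, −78 to −20 °C; pH 7 buffer, MeOH, H2O2, 0 °C
Reagents that add atoms: none
Why: Reagent-controlled boron aldol reaction: soft enolisation at the unhindered α-methylene (not at the tertiary C3''–H) gives the Z-enolate 14, whose chair (Zimmerman–Traxler) transition state makes C2 and C3 syn, and the isopinocampheyl ligands are expected to join the aldehyde si face to the enolate re face at C3, so that 2S,3S does not rest on the unknown bias of the neighbouring C3'' centre alone.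

Step 9
Reactants: 15 (1S,2S)-2-Flv-6,6-diethoxy-1-hydroxy-1-(4-methoxyphenyl)hex-4-yn-3-one
Product: 17 (2S,3S)-3-Flv-2-(4-methoxyphenyl)-4-oxo-3,4-dihydro-2H-pyran-6-carbaldehyde, via acetal 16 (not isolated)
Conditions: AuCl3 (5 mol%), CH2Cl2, rt; then CF3CO2H/H2O, 0 °C
Reagents that add atoms: water, O
Why: AuCl3-catalysed 6-endo-dig hydroalkoxylation of the β-hydroxy ynone (the hydroxyl adds to the alkyne carbon β to the ketone) carries the syn aldol centres unchanged into the 2,3-cis-dihydropyranone 16, and aqueous acid then hydrolyses the acetal to the aldehyde without enolising C3.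

Step 10
Reactants: 17 (2S,3S)-3-Flv-2-(4-methoxyphenyl)-4-oxo-3,4-dihydro-2H-pyran-6-carbaldehyde
Product: 18 (2S,3S)-3-Flv-2-(4-methoxyphenyl)-4-oxo-3,4-dihydro-2H-pyran-6-carboxylic acid
Conditions: NaClO2, NaH2PO4, 2-methyl-2-butene, t-BuOH/H2O, 0 °C to rt
Reagents that add atoms: sodium chlorite, [Na+].[O-]Cl=O
Why: Pinnick oxidation of the aldehyde to the acid at about pH 4, with 2-methyl-2-butene consuming the hypochlorous acid by-product before it can chlorinate the electron-rich rings.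

Step 11
Reactants: 18 (2S,3S)-3-Flv-2-(4-methoxyphenyl)-4-oxo-3,4-dihydro-2H-pyran-6-carboxylic acid
Product: 20 (2S,3S)-6-(diazoacetyl)-3-Flv-2-(4-methoxyphenyl)-2,3-dihydro-4H-pyran-4-one, via acid chloride 19 (not isolated)
Conditions: Me2C=C(Cl)NMe2, CH2Cl2, 0 °C; then Me3SiCHN2, MeCN/THF, 0 °C
Reagents that add atoms: (trimethylsilyl)diazomethane, C[Si](C)(C)C=[N+]=[N-]
Why: Acid chloride formation with a neutral α-chloroenamine followed by C-acylation of the diazoalkane, with loss of the silyl group as Me3SiCl, is the standard diazomethyl ketone synthesis and exposes the cis centres to neither acid nor base.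

Step 12
Reactants: 20 (2S,3S)-6-(diazoacetyl)-3-Flv-2-(4-methoxyphenyl)-2,3-dihydro-4H-pyran-4-one; 21 (triisopropylsiloxy)acetylene
Product: 25 (2S,3S)-3-Flv-5-hydroxy-2-(4-methoxyphenyl)-7-[(triisopropylsilyl)oxy]-2,3-dihydro-4H-chromen-4-one, via vinylketene 22 (not isolated), via cyclobutenone 23 (not isolated), via dienylketene 24 (not isolated)
Conditions: 21 (3 equiv), ClCH2CH2Cl (degassed), hν (LED, 390–405 nm), 20 °C; then 80 °C
Reagents that add atoms: none
Why: Danheiser benzannulation in its photochemical Wolff form: photolysis of 20 releases N2 and C8a migrates from the acyl carbon to the diazo carbon, giving vinylketene 22 (O=C5=C8H–C8a=C4a), which adds siloxyalkyne 21 in a thermal [2+2] cycloaddition to form 4-vinylcyclobutenone 23. Four-electron electrocyclic opening of 23 (cleavage of C5–C8) gives dienylketene 24, and ring A is closed by six-electron electrocyclisation of 24 with formation of C4a–C5, followed by tautomerisation to the phenol. The closest known reaction type is this same annulation of α-diazo enones with siloxyalkynes, applied here to a diazo enone whose alkene is the enol-ether bond of a dihydropyranone. No stereocentre is formed; the four existing ones only have to survive, which the neutral medium free of acid and base secures. The selectivity required is the [2+2] regiochemistry, secured by the polarisation of the partners: the nucleophilic CH terminus of the ynol ether bonds to the electrophilic ketene carbon C5 (C5–C6) and the silyloxy carbon to C8 (C7–C8), which fixes 5-OH and 7-OSi, while the ketene arm lies trans to C4 across C4a=C8a so that closure onto the C4 carbonyl is impossible. Light of 390–405 nm is chosen to excite only the diazo ketone and not the flavanone or benzyl ether chromophores, and the new 5-OH is hydrogen-bonded to C4=O, which slows its acylation by ketene.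

Step 13
Reactants: 25 (2S,3S)-3-Flv-5-hydroxy-2-(4-methoxyphenyl)-7-[(triisopropylsilyl)oxy]-2,3-dihydro-4H-chromen-4-one
Product: 26 (2S,3S)-3-Flv-5,7-dihydroxy-2-(4-methoxyphenyl)-2,3-dihydro-4H-chromen-4-one
Conditions: Bu4NF/AcOH (1:1), THF, 0 °C
Reagents that add atoms: none
Why: Fluoride-mediated cleavage of the aryl silyl ether, buffered with acetic acid so that the 2,3-cis flavanone, which epimerises at C3 under base, never meets a free phenoxide or basic fluoride.

Step 14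
Reactants: 26 (2S,3S)-3-Flv-5,7-dihydroxy-2-(4-methoxyphenyl)-2,3-dihydro-4H-chromen-4-one
Product: 27 (2S,3S)-5,7-dihydroxy-3-[(2R,3S)-5,7-dihydroxy-2-(4-hydroxyphenyl)-4-oxo-3,4-dihydro-2H-chromen-3-yl]-2-(4-methoxyphenyl)-2,3-dihydro-4H-chromen-4-one (CNP0196568.4)
Conditions: H2 (1 atm), 10% Pd/C, EtOAc/MeOH, rt
Reagents that add atoms: none
Why: Catalytic hydrogenolysis over Pd/C removes the three benzyl ethers under neutral conditions, while the aryl methyl ether, the hydrogen-bonded aryl ketones and the cyclic benzylic C2–O bonds are stable at ambient pressure.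

Compound list

1 | 2,4,6-trihydroxyacetophenone | CC(=O)c1c(O)cc(O)cc1O | starting material
2 | 1-[2,4-bis(benzyloxy)-6-hydroxyphenyl]ethan-1-one | CC(=O)c1c(O)cc(OCc2ccccc2)cc1OCc1ccccc1 | intermediate
3 | (E)-1-[2,4-bis(benzyloxy)-6-hydroxyphenyl]-3-(dimethylamino)prop-2-en-1-one (enaminone, not isolated) | CN(C)/C=C/C(=O)c1c(O)cc(OCc2ccccc2)cc1OCc1ccccc1 | intermediate
4 | 5,7-bis(benzyloxy)-4H-chromen-4-one | O=c1ccoc2cc(OCc3ccccc3)cc(OCc3ccccc3)c12 | intermediate
5 | 4-(benzyloxy)phenylboronic acid | OB(O)c1ccc(OCc2ccccc2)cc1 | starting material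
6 | (2R)-5,7-bis(benzyloxy)-2-[4-(benzyloxy)phenyl]-2,3-dihydro-4H-chromen-4-one | O=C1C[C@H](c2ccc(OCc3ccccc3)cc2)Oc2cc(OCc3ccccc3)cc(OCc3ccccc3)c12 | intermediate
7 | lithium (2R)-5,7-bis(benzyloxy)-2-[4-(benzyloxy)phenyl]-2H-chromen-4-olate (lithium enolate of 6, not isolated) | [Li]OC1=C[C@H](c2ccc(OCc3ccccc3)cc2)Oc2cc(OCc3ccccc3)cc(OCc3ccccc3)c12 | intermediate
8 | (2R,3S)-3-allyl-5,7-bis(benzyloxy)-2-[4-(benzyloxy)phenyl]-2,3-dihydro-4H-chromen-4-one (2,3-trans) | C=CC[C@@H]1C(=O)c2c(OCc3ccccc3)cc(OCc3ccccc3)cc2O[C@H]1c1ccc(OCc2ccccc2)cc1 | intermediate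
9 | 2-[(2R,3S)-5,7-bis(benzyloxy)-2-[4-(benzyloxy)phenyl]-4-oxo-3,4-dihydro-2H-chromen-3-yl]acetaldehyde (2-Flv-acetaldehyde) | O=CC[C@@H]1C(=O)c2c(OCc3ccccc3)cc(OCc3ccccc3)cc2O[C@H]1c1ccc(OCc2ccccc2)cc1 | intermediate
10 | 3,3-diethoxyprop-1-yne | C#CC(OCC)OCC | starting material
11 | 1-Flv-5,5-diethoxypent-3-yn-2-ol (both carbinol epimers) | CCOC(OCC)C#CC(O)C[C@@H]1C(=O)c2c(OCc3ccccc3)cc(OCc3ccccc3)cc2O[C@H]1c1ccc(OCc2ccccc2)cc1 | intermediate
12 | 1-Flv-5,5-diethoxypent-3-yn-2-one | CCOC(OCC)C#CC(=O)C[C@@H]1C(=O)c2c(OCc3ccccc3)cc(OCc3ccccc3)cc2O[C@H]1c1ccc(OCc2ccccc2)cc1 | intermediate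
13 | 4-methoxybenzaldehyde | COc1ccc(C=O)cc1 | starting material
14 | (Z)-1-Flv-5,5-diethoxypent-1-en-3-yn-2-yl bis(isopinocampheyl)borinate (Z-boron enolate of 12, not isolated) | CCOC(OCC)C#C/C(OB([C@@H]1C[C@@H]2C[C@@H](C2(C)C)[C@H]1C)[C@@H]1C[C@@H]2C[C@@H](C2(C)C)[C@H]1C)=C/[C@@H]1C(=O)c2c(OCc3ccccc3)cc(OCc3ccccc3)cc2O[C@H]1c1ccc(OCc2ccccc2)cc1 | intermediate
15 | (1S,2S)-2-Flv-6,6-diethoxy-1-hydroxy-1-(4-methoxyphenyl)hex-4-yn-3-one (syn aldol) | COc1ccc([C@@H](O)[C@@H](C(=O)C#CC(OCC)OCC)[C@@H]2C(=O)c3c(OCc4ccccc4)cc(OCc4ccccc4)cc3O[C@H]2c2ccc(OCc3ccccc3)cc2)cc1 | intermediate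
16 | (2S,3S)-6-(diethoxymethyl)-3-Flv-2-(4-methoxyphenyl)-2,3-dihydro-4H-pyran-4-one (2,3-cis, not isolated) | COc1ccc([C@H]2OC(C(OCC)OCC)=CC(=O)[C@H]2[C@@H]2C(=O)c3c(OCc4ccccc4)cc(OCc4ccccc4)cc3O[C@H]2c2ccc(OCc3ccccc3)cc2)cc1 | intermediate
17 | (2S,3S)-3-Flv-2-(4-methoxyphenyl)-4-oxo-3,4-dihydro-2H-pyran-6-carbaldehyde | COc1ccc([C@H]2OC(C=O)=CC(=O)[C@H]2[C@@H]2C(=O)c3c(OCc4ccccc4)cc(OCc4ccccc4)cc3O[C@H]2c2ccc(OCc3ccccc3)cc2)cc1 | intermediate
18 | (2S,3S)-3-Flv-2-(4-methoxyphenyl)-4-oxo-3,4-dihydro-2H-pyran-6-carboxylic acid | COc1ccc([C@H]2OC(C(=O)O)=CC(=O)[C@H]2[C@@H]2C(=O)c3c(OCc4ccccc4)cc(OCc4ccccc4)cc3O[C@H]2c2ccc(OCc3ccccc3)cc2)cc1 | intermediate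
19 | (2S,3S)-3-Flv-2-(4-methoxyphenyl)-4-oxo-3,4-dihydro-2H-pyran-6-carbonyl chloride (not isolated) | COc1ccc([C@H]2OC(C(=O)Cl)=CC(=O)[C@H]2[C@@H]2C(=O)c3c(OCc4ccccc4)cc(OCc4ccccc4)cc3O[C@H]2c2ccc(OCc3ccccc3)cc2)cc1 | intermediate
20 | (2S,3S)-6-(diazoacetyl)-3-Flv-2-(4-methoxyphenyl)-2,3-dihydro-4H-pyran-4-one | COc1ccc([C@H]2OC(C(=O)C=[N+]=[N-])=CC(=O)[C@H]2[C@@H]2C(=O)c3c(OCc4ccccc4)cc(OCc4ccccc4)cc3O[C@H]2c2ccc(OCc3ccccc3)cc2)cc1 | intermediate
21 | (triisopropylsiloxy)acetylene | C#CO[Si](C(C)C)(C(C)C)C(C)C | starting material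
22 | 2-[(2S,3S)-3-Flv-2-(4-methoxyphenyl)-4-oxo-3,4-dihydro-2H-pyran-6-yl]ethen-1-one (vinylketene, not isolated) | COc1ccc([C@H]2OC(C=C=O)=CC(=O)[C@H]2[C@@H]2C(=O)c3c(OCc4ccccc4)cc(OCc4ccccc4)cc3O[C@H]2c2ccc(OCc3ccccc3)cc2)cc1 | intermediate
23 | 4-[(2S,3S)-3-Flv-2-(4-methoxyphenyl)-4-oxo-3,4-dihydro-2H-pyran-6-yl]-3-[(triisopropylsilyl)oxy]cyclobut-2-en-1-one (either configuration at the ring sp3 carbon, not isolated) | COc1ccc([C@H]2OC(C3C(=O)C=C3O[Si](C(C)C)(C(C)C)C(C)C)=CC(=O)[C@H]2[C@@H]2C(=O)c3c(OCc4ccccc4)cc(OCc4ccccc4)cc3O[C@H]2c2ccc(OCc3ccccc3)cc2)cc1 | intermediate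
24 | (3E)-4-[(2S,3S)-3-Flv-2-(4-methoxyphenyl)-4-oxo-3,4-dihydro-2H-pyran-6-yl]-3-[(triisopropylsilyl)oxy]buta-1,3-dien-1-one (dienylketene, pyranyl group cis to the ketene arm, not isolated) | COc1ccc([C@H]2OC(/C=C(O[Si](C(C)C)(C(C)C)C(C)C)\C=C=O)=CC(=O)[C@H]2[C@@H]2C(=O)c3c(OCc4ccccc4)cc(OCc4ccccc4)cc3O[C@H]2c2ccc(OCc3ccccc3)cc2)cc1 | intermediate
25 | (2S,3S)-3-Flv-5-hydroxy-2-(4-methoxyphenyl)-7-[(triisopropylsilyl)oxy]-2,3-dihydro-4H-chromen-4-one | COc1ccc([C@H]2Oc3cc(O[Si](C(C)C)(C(C)C)C(C)C)cc(O)c3C(=O)[C@H]2[C@@H]2C(=O)c3c(OCc4ccccc4)cc(OCc4ccccc4)cc3O[C@H]2c2ccc(OCc3ccccc3)cc2)cc1 | intermediate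
26 | (2S,3S)-3-Flv-5,7-dihydroxy-2-(4-methoxyphenyl)-2,3-dihydro-4H-chromen-4-one | COc1ccc([C@H]2Oc3cc(O)cc(O)c3C(=O)[C@H]2[C@@H]2C(=O)c3c(OCc4ccccc4)cc(OCc4ccccc4)cc3O[C@H]2c2ccc(OCc3ccccc3)cc2)cc1 | intermediate
27 | (2S,3S)-5,7-dihydroxy-3-[(2R,3S)-5,7-dihydroxy-2-(4-hydroxyphenyl)-4-oxo-3,4-dihydro-2H-chromen-3-yl]-2-(4-methoxyphenyl)-2,3-dihydro-4H-chromen-4-one | COc1ccc([C@H]2Oc3cc(O)cc(O)c3C(=O)[C@H]2[C@@H]2C(=O)c3c(O)cc(O)cc3O[C@H]2c2ccc(O)cc2)cc1 | target

Total step count: 14. Longest linear sequence: 14 steps (1 to 27); the coupling partners 5, 10, 13 and 21 are bought.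

Steps most likely to fail

Step 12. Process at risk: photons may be taken up by the flavanone or product chromophores, so that the Wolff shift is slow and the ketene is lost to secondary photoreactions or to acylation of the newly formed phenol. Fallback, setting out from 20 and returning at 25: the same vinylketene is made in the dark. PhCO2Ag-catalysed Wolff rearrangement of 20 in dioxane/H2O under ultrasound (no base) gives the homologous acid, 2-[(2S,3S)-3-Flv-2-(4-methoxyphenyl)-4-oxo-3,4-dihydro-2H-pyran-6-yl]acetic acid F1. Me2C=C(Cl)NMe2 converts it into the corresponding acetyl chloride F2. Slow addition of iPr2NEt to F2 and 21 in toluene at 60–80 °C releases vinylketene 22 by dehydrochlorination, and 22 proceeds thermally through 23 and 24 to 25.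

Step 8. Process at risk: poor facial selectivity if the bias of C3'' opposes the boron ligands, or partial enolisation towards C3''. Fallback, setting out from 9 and returning at 15: an auxiliary fixes the sense. Pinnick oxidation of 9 gives Flv-acetic acid F3. PivCl/Et3N, then (S)-4-benzyloxazolidin-2-one and LiCl, gives the N-acyl oxazolidinone F4. The Evans syn aldol reaction (Bu2BOTf, iPr2NEt, 13, −78 to 0 °C) should give the (2S,3S) aldol adduct F5 under auxiliary control. LiSEt in THF at −20 °C gives the S-ethyl thioester F6. PdCl2(dppf)/CuI-mediated coupling of F6 with alkyne 10 (tri(2-furyl)phosphine, Et3N, DMF) gives 15.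

Step 4. Process at risk: ring opening of the enolate by retro-oxa-Michael elimination of the phenoxide (erosion of C2'' and chalcone formation) while C-alkylation is slow, or double alkylation. Fallback, setting out from 6 and returning at 8: enolate 7 is trapped on oxygen within minutes at −78 °C (allyl chloroformate, TMEDA) as the allyl enol carbonate F7. Pd(PPh3)4 in THF at rt converts F7 into 8 by decarboxylative Tsuji allylation, the allyl group again entering anti to the C2'' aryl group.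

Further compounds

F1 | step 12 | 2-[(2S,3S)-3-Flv-2-(4-methoxyphenyl)-4-oxo-3,4-dihydro-2H-pyran-6-yl]acetic acid | COc1ccc([C@H]2OC(CC(=O)O)=CC(=O)[C@H]2[C@@H]2C(=O)c3c(OCc4ccccc4)cc(OCc4ccccc4)cc3O[C@H]2c2ccc(OCc3ccccc3)cc2)cc1
F2 | step 12 | 2-[(2S,3S)-3-Flv-2-(4-methoxyphenyl)-4-oxo-3,4-dihydro-2H-pyran-6-yl]acetyl chloride | COc1ccc([C@H]2OC(CC(=O)Cl)=CC(=O)[C@H]2[C@@H]2C(=O)c3c(OCc4ccccc4)cc(OCc4ccccc4)cc3O[C@H]2c2ccc(OCc3ccccc3)cc2)cc1
F3 | step 8 | 2-[(2R,3S)-5,7-bis(benzyloxy)-2-[4-(benzyloxy)phenyl]-4-oxo-3,4-dihydro-2H-chromen-3-yl]acetic acid | OC(=O)C[C@@H]1C(=O)c2c(OCc3ccccc3)cc(OCc3ccccc3)cc2O[C@H]1c1ccc(OCc2ccccc2)cc1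
F4 | step 8 | (4S)-4-benzyl-3-(2-Flv-acetyl)-1,3-oxazolidin-2-one | O=C(C[C@@H]1C(=O)c2c(OCc3ccccc3)cc(OCc3ccccc3)cc2O[C@H]1c1ccc(OCc2ccccc2)cc1)N1[C@@H](Cc2ccccc2)COC1=O
F5 | step 8 | (4S)-4-benzyl-3-[(2S,3S)-2-Flv-3-hydroxy-3-(4-methoxyphenyl)propanoyl]-1,3-oxazolidin-2-one | COc1ccc([C@@H](O)[C@@H](C(=O)N2[C@@H](Cc3ccccc3)COC2=O)[C@@H]2C(=O)c3c(OCc4ccccc4)cc(OCc4ccccc4)cc3O[C@H]2c2ccc(OCc3ccccc3)cc2)cc1
F6 | step 8 | S-ethyl (2S,3S)-2-Flv-3-hydroxy-3-(4-methoxyphenyl)propanethioate | COc1ccc([C@@H](O)[C@@H](C(=O)SCC)[C@@H]2C(=O)c3c(OCc4ccccc4)cc(OCc4ccccc4)cc3O[C@H]2c2ccc(OCc3ccccc3)cc2)cc1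
F7 | step 4 | allyl (2R)-5,7-bis(benzyloxy)-2-[4-(benzyloxy)phenyl]-2H-chromen-4-yl carbonate | C=CCOC(=O)OC1=C[C@H](c2ccc(OCc3ccccc3)cc2)Oc2cc(OCc3ccccc3)cc(OCc3ccccc3)c12
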